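(The readings are simulated with made-up constants.)

1. I began with an easy step, dividing the gains between dissolved substrate readings of the ash run, which is this flask followed so far, by the minutes they took, because I had to decide whether the next run should take more solid substrate.

- ash: solid substrate 21 mM; partner 1.8 equiv; the very flask that is asked about, followed so far
- flask: solid substrate 21 mM; partner 1.80 equiv; time 5.0 h

ash run (percent of the solid substrate charged)

| time / min | target / % | dissolved substrate / % | solid substrate / % |
|---|---|---|---|
| 2.00 | 0 | 3 | 96 |
| 3.00 | 3 | 4 | 94 |
| 4.00 | 2 | 6 | 92 |
| 6.00 | 0 | 9 | 88 |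
| 10.0 | 3 | 16 | 85 |
| 15.0 | 3 | 20 | 78 |
| 25.0 | 1 | 26 | 71 |

(each reading ± 1.5 percentage points)

- solid, in amounts per volume of the solution: solid substrate
- at the start none of the solid substrate is in solution
- dissolved substrate means what is dissolved; the solid is not counted in it

1. how much target there is at 5.0 h, in percent of the solid substrate charged
2. concentration of dissolved substrate in solution at 5.0 h, in percent of saturation

2. Up to 6.00 min dissolved substrate gained 0.315 mM min⁻¹ at a mean level of 0.945 mM, and from 15.0 min to 25.0 min it gained 0.126 mM min⁻¹ at 4.83 mM.

3. I took the gain to fall in a straight line with the level, and that line reached zero at a reading of 7.42 mM, the ceiling of dissolved substrate, which I read as a solubility limit and treated as a concentration and not as a share of the charge.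

4. The same line put the half-time of the gap to that ceiling at 14.2 min, far shorter than the 5.0 h asked, and the ceiling stood below the charge of 21 mM, so I kept the next run at that charge, since by this reckoning extra solid promised no extra dissolved substrate.

5. The forecast gave 40% target and 85% of saturation, holding that “dissolved substrate sits a little below saturation”.

6. The flask gave 11.5% target and 93.8% of saturation at 5.0 h, and with the self-condensation of partner struck out its target came to 30.4%. Dissolved substrate in this flask then stood at 35.3% of the charge, where my ceiling, a reading with the scatter of the ash run, came to 35.3%.

    solid substrate ⇌ dissolved substrate, rate k1*(cs1 - [dissolved substrate]) while solid is left; crystals form when [dissolved substrate] > cs1 (solubility = 7.90 mM, k = 0.0500 min⁻¹)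
    dissolved substrate + partner → target (k = 0.130 L mol⁻¹ min⁻¹)
    2 dissolved substrate → side product (k = 0.190 L mol⁻¹ min⁻¹)
    partner → decomposed reagent (k = 0.00180 min⁻¹)
    target ⇌ isomer of the product (K = 0.530, k = 2.40 × 10⁻⁴ min⁻¹)
    2 partner → self-condensation product (k = 0.250 L mol⁻¹ min⁻¹)

7. For the neighbour charged with 84 mM of solid substrate, the same ceiling came to 8.83% of its charge, and that flask held 8.81% dissolved at 5.00 h, with 4.38% target.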